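## Structural features

The target is a flat, achiral pentacycle: a coumestan core with a sixth-position lactone, plus a 2,2-dimethyl-3,4-dihydro-2H-pyran ring fused to ring A. The core consists of ring A (C1 to C4a and C11b), the pyranone (O5, C6, C6a, C11a, C11b, C4a), the furan (C6a, C6b, C10a, O11, C11a) and ring D (C6b to C10a). The extra pyran ring has its oxygen on C1 and its benzylic CH2 on C2. Ring A is substituted at every position but C4: pyran oxygen at C1, pyran CH2 at C2, methoxy at C3, the lactone oxygen O5 at C4a and the bond to C11a at C11b. Ring D carries the only free phenol, at C9, para to C6b. There is no stereocentre, so the problem is purely one of regiochemistry. The fragile points are the lactone (opened reversibly by base), the C9 phenol, the benzylic CH2 of the pyran ring, and the electron-rich ring A (C4–H is ortho to the methoxy group and para to the pyran oxygen; C11b is para to the methoxy group). All of these are sensitive to oxidants. The real difficulty is to place three different oxygen substituents in the right order around ring A, next to a C11a–C11b bond flanked by two oxygen-bearing carbons. The key step uses the fact that, in a 2-arylbenzofuran-3-carboxylic acid, C4a–H is the only hydrogen ortho to the C11a–C11b bond, because C1 is already the pyran ether carbon. The C6 carboxyl group can therefore form the O5–C4a bond at one site only.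

## Logic of the disconnections

**16 to 15.** Backwards, an acetyl group is placed on the C9 oxygen. A free phenol would not survive an oxidant able to functionalize an aromatic C–H bond, so the oxygen is carried as the ester through the oxidation. Nothing is simplified in the skeleton; the gain is a mild last step. The forward methanolysis must take off the aryl ester and leave the lactone closed.

**15 to 14.** The O5–C4a bond is cut, which opens the pyranone to a C6 carboxylic acid on the benzofuran and a C4a–H on ring A. This is the strategic cut. It lowers ring A from three oxygen substituents to two, so ring A can come from 4, where the two oxygens already sit correctly relative to the acyl carbon. The forward step must oxygenate one aromatic C–H bond in the presence of the more nucleophilic C4–H, the ipso carbon C11b para to a methoxy group, and a benzylic CH2.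

**14 to 13 to 12.** Backwards, the acetyl group is removed; then one benzyl group is put on the C9 oxygen, another on the carboxyl oxygen, and the C=C bond of a 2H-chromene is restored. These three features are chosen together because a single hydrogenation removes both benzyl groups and saturates the pyran ring. This saves a separate ester hydrolysis and a separate alkene reduction. The forward demands are that the hydrogenation leaves the furan double bond alone and that acetylation takes the phenol but not the carboxylate.

**12 to 10 and 3.** The C6a–C6b and O11–C10a bonds are cut, the two bonds that join ring D to the furan. The enol of 10 supplies C6a and O11 as a carbon, oxygen double nucleophile; 3 supplies C6b and C10a as neighbouring C–I and C–Br carbons. The tetracycle falls into a bicyclic keto ester and a monocyclic arene, and the route becomes convergent. The forward step must make the C–C bond first, at the iodide, so that the benzyloxy group ends para to C6b, at C9.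

**10 to 8 and 9.** The C6–C6a bond is cut. The carboxyl carbon comes from 9 by enolate acylation of the methyl ketone 8. The demand is acyl transfer, not benzyl transfer, and a base that leaves the chromene alone.

**8 to 6 to 4 and 5.** First the bond between ring A C2 and the pyran CH is cut, then the O–C(CH3)2 bond. In 4 the hydroxyl has only one free ortho carbon, the one between hydroxyl and methoxy; the other carries the acetyl group. A propargyl ether rearrangement can therefore fuse the pyran ring in one orientation only. All five ring A substituents are thus traced to one commercial arene. The demand is O-alkylation of a chelated phenol by a tertiary propargylic chloride.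

**3 to 2 to 1.** The C–I bond and then the O–CH2Ph bond are cut. The ether oxygen directs iodine to its para position, which gives the halogen pattern needed in 12. The demand is para selectivity in the iodination.

## Other disconnections considered

**Alternative 1:** The cut runs through C6a–C6b and O11–C11a at the pterocarpan oxidation level.
- **Forward key step:** The pyrano-fused 2H-chromene A1 (ring A with its methoxy group and dimethyldihydropyran ring, plus the O5–C6H2–C6a=C11a unit) and 5-(benzyloxy)-2-iodophenol A2 would be joined with Pd(OAc)2 and Ag2CO3. The aryl–palladium species would add syn across the chromene alkene, aryl to C6a, and the phenol oxygen would capture the benzylic palladium at C11a to give the cis-fused pterocarpan A3.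
- **In favour:** Two bonds and one ring form in one convergent step. All ring A oxygens are in place before the union, so no C–H oxygenation is needed next to an ipso carbon activated by a para-methoxy group. On bond-forming efficiency and on freedom from oxidative risk at ring A this plan is the better one. The cis fusion needs no control, since both stereocentres are erased later.
- **Against:** A3 lies three two-electron oxidations below the coumestan. Dehydrogenation across C6a–C11a and oxidation of the C6 methylene would have to distinguish that methylene from the benzylic CH2 of the pyran ring and spare the benzyl ether. A1 needs a ring A with three differentiated oxygens and two different pyran rings, a regiochemical problem that 4 avoids in the chosen plan. Silver is used stoichiometrically.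
- **Comparison:** Both key steps are palladium-mediated. The chosen plan works at the final oxidation level with one two-electron oxidation, whereas this alternative makes two stereocentres only to destroy them. The estimated step count is about equal or slightly higher (synthesis of A1 and A2, union, two oxidations, debenzylation).

**Alternative 2:** The cut runs through C11a–C11b and O5–C6.
- **Forward key step:** 6-(Benzyloxy)-2-bromo-1-benzofuran-3-carboxylic acid A4 and phloroglucinol A5 would be heated with CuSO4 in aqueous NaOH. This is a Hurtley-type C-arylation assisted by the neighbouring carboxylate; lactonization on acidification would give the coumestan diol A6.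
- **In favour:** The symmetry of A5 removes any regiochemical question from both the C–C coupling and the lactone closure. The C4a oxygen arrives with A5, so no oxidant is needed, and the medium is water. On these points the alternative is equal or better.
- **Against:** The methyl ether and the pyran ring must then be installed on A6. This means telling the C1 and C3 hydroxyls apart; the C3 hydroxyl, vinylogous to the lactone carbonyl, should be the more acidic, but the distinction is not enforced by structure. Propargylation at the C1 oxygen, rearrangement to C2 and hydrogenation would follow. A polyphenolic coumestan is likely to be poorly soluble. Hot aqueous hydroxide may attack A4 at C2 by addition–elimination, and A5 may be arylated more than once.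
- **Comparison:** The step count should be about the same as the chosen plan. The chosen plan fixes the ring A pattern at the start by the structure of 4, not by late selective O-alkylation; the alternative avoids the oxidative step.

**Alternative 3:** The cut is at O11–C10a, with ring D still a cyclohexenone.
- **Forward key step:** The 1,4-diketone A7 (aryl ketone carbon C11a, ester-bearing C6a, C6b, and the enone carbonyl carbon C10a of the ring that becomes ring D) would be cyclodehydrated with TsOH under anhydrous conditions (Paal–Knorr) to the 4,5-dihydrobenzofuran A8. Dehydrogenation of ring D, hydrogenolysis of both benzyl ethers and lactonization would follow.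
- **In favour:** The furan is closed without a metal by a dependable cyclodehydration. The C4a oxygen is present from the start, so the lactone closes by simple acyl transfer. On security of the last ring closure this plan is the better one.
- **Against:** A7 requires a C6a–C6b bond between the α-carbon of a hindered aroylacetate and the α′-carbon of a vinylogous ester, a congested alkylation with O-alkylation and elimination as competitors. The enol ether of A8 is acid-labile in the step that forms it. Ring D needs a separate aromatization near the benzylic CH2 and the electron-rich ring A. Ring A needs a phloroglucinol-level ketone and an extra protecting group.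
- **Comparison:** The chemistry is polar and acid-catalysed, as against transition-metal C–H activation. This alternative builds ring D from non-aromatic carbons, whereas the chosen plan buys it as the intact arene 1. The step economy is clearly worse.

Key step: step 9

Remark: the target has no stereocentre, so no step has to set configuration and all structures are written without stereodescriptors; 11 forms as a racemic, enolizable compound.

## Route

**Step 1**
Reactants: 1 3-bromophenol
Product: 2 1-(benzyloxy)-3-bromobenzene
Conditions: BnBr, K2CO3, acetone, reflux
Reagents that add atoms: benzyl bromide, BrCc1ccccc1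
Why: Williamson ether synthesis; the phenoxide is alkylated by the primary benzylic bromide, and the ether both protects the future C9 oxygen and directs the next step.

**Step 2**
Reactants: 2 1-(benzyloxy)-3-bromobenzene
Product: 3 4-(benzyloxy)-2-bromo-1-iodobenzene
Conditions: N-iodosuccinimide, CF3CO2H (cat.), MeCN, rt
Reagents that add atoms: N-iodosuccinimide, O=C1CCC(=O)N1I
Why: Electrophilic aromatic iodination; the alkoxy group directs to its para position, the site between the two substituents is shielded and the remaining ortho site is less activated, so iodine should enter para to oxygen and ortho to bromine.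

**Step 3**
Reactants: 4 paeonol (2'-hydroxy-4'-methoxyacetophenone); 5 3-chloro-3-methylbut-1-yne
Product: 6 1-{4-methoxy-2-[(2-methylbut-3-yn-2-yl)oxy]phenyl}ethan-1-one
Conditions: DBU, CuCl2·2H2O (cat.), MeCN, 0 °C to rt
Reagents that add atoms: none
Why: Copper-catalysed propargylic etherification (Williamson-type O-alkylation through a copper acetylide ion pair); DBU frees the chelated phenoxide and the low temperature holds back elimination of 5.

**Step 4**
Reactants: 6 1-{4-methoxy-2-[(2-methylbut-3-yn-2-yl)oxy]phenyl}ethan-1-one
Product: 8 1-(5-methoxy-2,2-dimethyl-2H-chromen-8-yl)ethan-1-one, via ortho-allenylphenol 7 (not isolated)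
Conditions: N,N-diethylaniline, 185 °C
Reagents that add atoms: none
Why: Aryl propargyl ether Claisen rearrangement; the [3,3] shift can only reach the free ortho carbon between the ether oxygen and the methoxy group, enolization gives 7, and a 1,5-hydrogen shift followed by oxa-6π electrocyclization closes the 2H-pyran.

**Step 5**
Reactants: 8 1-(5-methoxy-2,2-dimethyl-2H-chromen-8-yl)ethan-1-one; 9 dibenzyl carbonate
Product: 10 benzyl 3-(5-methoxy-2,2-dimethyl-2H-chromen-8-yl)-3-oxopropanoate
Conditions: NaH, THF, reflux; then aq. HCl, 0 °C
Reagents that add atoms: none
Why: Crossed Claisen condensation of the methyl ketone enolate with a non-enolizable carbonate, driven by deprotonation of the keto ester formed; the benzyl ester is chosen so that it can be removed later by hydrogenolysis.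

**Step 6**
Reactants: 10 benzyl 3-(5-methoxy-2,2-dimethyl-2H-chromen-8-yl)-3-oxopropanoate; 3 4-(benzyloxy)-2-bromo-1-iodobenzene
Product: 12 benzyl 6-(benzyloxy)-2-(5-methoxy-2,2-dimethyl-2H-chromen-8-yl)-1-benzofuran-3-carboxylate, via C-arylated keto ester 11 (not isolated)
Conditions: CuI (10 mol %), K2CO3, THF, 100 °C (sealed tube)
Reagents that add atoms: none
Why: Copper-catalysed domino arylation of a β-keto ester with an ortho-dihaloarene; Ullmann-type C-arylation of the enolate takes the more reactive C–I carbon to give 11, whose enolate oxygen then closes the furan by intramolecular O-arylation at C–Br, which places the benzyloxy group para to the new C–C bond (position 6 of the benzofuran).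

**Step 7**
Reactants: 12 benzyl 6-(benzyloxy)-2-(5-methoxy-2,2-dimethyl-2H-chromen-8-yl)-1-benzofuran-3-carboxylate
Product: 13 6-hydroxy-2-(5-methoxy-2,2-dimethyl-3,4-dihydro-2H-chromen-8-yl)-1-benzofuran-3-carboxylic acid
Conditions: H2 (1 atm), 10% Pd/C, EtOAc/MeOH, rt
Reagents that add atoms: none
Why: Heterogeneous hydrogenation; hydrogenolysis of the benzyl ether and benzyl ester and saturation of the disubstituted chromene alkene should all proceed under the same mild conditions, while the tetrasubstituted, carboxyl-conjugated furan double bond is not reduced.

**Step 8**
Reactants: 13 6-hydroxy-2-(5-methoxy-2,2-dimethyl-3,4-dihydro-2H-chromen-8-yl)-1-benzofuran-3-carboxylic acid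
Product: 14 6-acetoxy-2-(5-methoxy-2,2-dimethyl-3,4-dihydro-2H-chromen-8-yl)-1-benzofuran-3-carboxylic acid
Conditions: Ac2O, aq. NaOH, THF, 0 °C; then HCl to pH 3
Reagents that add atoms: acetic anhydride, CC(=O)OC(C)=O
Why: Schotten–Baumann acetylation; in cold aqueous base only the phenoxide is acylated durably, and the carboxylate stays as its sodium salt and returns as the free acid on acidification.

**Step 9**
Reactants: 14 6-acetoxy-2-(5-methoxy-2,2-dimethyl-3,4-dihydro-2H-chromen-8-yl)-1-benzofuran-3-carboxylic acid
Product: 15 9-acetoxy-3-methoxycoumestan carrying a 2,2-dimethyl-3,4-dihydro-2H-pyran ring fused at C1 (pyran oxygen) and C2 (pyran CH2), the 9-O-acetyl derivative of the target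
Conditions: Pd(OAc)2 (10 mol %), N-acetylglycine (30 mol %), PhI(OAc)2, KOAc, t-BuOH, 80 °C
Reagents that add atoms: none
Why: Carboxyl-directed C–H lactonization, the closest known reaction type being the palladium-catalysed dehydrogenative cyclization of biaryl-2-carboxylic acids to benzo[c]chromen-6-ones. The potassium carboxylate of 14 binds divalent palladium, and acetate-assisted concerted metalation–deprotonation at C4a–H (helped by the amino acid ligand) should give a seven-membered palladacycle made of Pd, O, C6, C6a, C11a, C11b and C4a. PhI(OAc)2 then oxidizes the metal to tetravalent palladium, and C–O reductive elimination forms O5–C4a, closing the six-membered pyranone by contraction of the palladacycle, not by attack of a free oxygen radical or cation on the ring. No stereocentre is formed. Site selectivity between the two carbons ortho to the C11a–C11b bond is secured by the substrate, because C1 is already the pyran ether carbon and only C4a carries hydrogen. Chemoselectivity is needed against the nucleophilic C4–H, against ipso attack at C11b (para to the methoxy group, which would lead to a dearomatized spirolactone) and against the benzylic CH2. The carboxylate-tethered, inner-sphere metalation can reach only C4a, and the non-acidic alcohol solvent keeps the trivalent iodine oxidant from attacking ring A directly. This is the reason the palladium manifold is preferred here to a copper and peroxide radical manifold. The acetate keeps the C9 oxygen from being oxidized.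

**Step 10**
Reactants: 15 the 9-O-acetyl derivative of the target
Product: 16 9-hydroxy-3-methoxycoumestan carrying a 2,2-dimethyl-3,4-dihydro-2H-pyran ring fused at C1 (pyran oxygen) and C2 (pyran CH2), CNP0304440.0
Conditions: K2CO3, MeOH, 0 °C to rt; then aq. HCl to pH 4
Reagents that add atoms: none
Why: Base-mediated methanolysis (transesterification) of the aryl acetate, which is far more electrophilic than the conjugated lactone; any opening of the lactone by methoxide is reversed on acidification.

## Compound list

1 | 3-bromophenol | Oc1cccc(Br)c1 | starting material
2 | 1-(benzyloxy)-3-bromobenzene | Brc1cccc(OCc2ccccc2)c1 | intermediate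
3 | 4-(benzyloxy)-2-bromo-1-iodobenzene | Brc1cc(OCc2ccccc2)ccc1I | intermediate
4 | paeonol (2'-hydroxy-4'-methoxyacetophenone) | CC(=O)c1ccc(OC)cc1O | starting material
5 | 3-chloro-3-methylbut-1-yne | CC(C)(Cl)C#C | starting material
6 | 1-{4-methoxy-2-[(2-methylbut-3-yn-2-yl)oxy]phenyl}ethan-1-one | CC(=O)c1ccc(OC)cc1OC(C)(C)C#C | intermediate
7 | 1-[2-hydroxy-4-methoxy-3-(3-methylbuta-1,2-dien-1-yl)phenyl]ethan-1-one (not isolated) | CC(=O)c1ccc(OC)c(C=C=C(C)C)c1O | intermediate
8 | 1-(5-methoxy-2,2-dimethyl-2H-chromen-8-yl)ethan-1-one | CC(=O)c1ccc(OC)c2C=CC(C)(C)Oc12 | intermediate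
9 | dibenzyl carbonate | O=C(OCc1ccccc1)OCc1ccccc1 | starting material
10 | benzyl 3-(5-methoxy-2,2-dimethyl-2H-chromen-8-yl)-3-oxopropanoate | O=C(CC(=O)OCc1ccccc1)c1ccc(OC)c2C=CC(C)(C)Oc12 | intermediate
11 | benzyl 2-[4-(benzyloxy)-2-bromophenyl]-3-(5-methoxy-2,2-dimethyl-2H-chromen-8-yl)-3-oxopropanoate (racemic, enolizable, not isolated) | O=C(C(c1ccc(OCc2ccccc2)cc1Br)C(=O)OCc1ccccc1)c1ccc(OC)c2C=CC(C)(C)Oc12 | intermediate
12 | benzyl 6-(benzyloxy)-2-(5-methoxy-2,2-dimethyl-2H-chromen-8-yl)-1-benzofuran-3-carboxylate | O=C(OCc1ccccc1)c1c(-c2ccc(OC)c3C=CC(C)(C)Oc23)oc2cc(OCc3ccccc3)ccc12 | intermediate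
13 | 6-hydroxy-2-(5-methoxy-2,2-dimethyl-3,4-dihydro-2H-chromen-8-yl)-1-benzofuran-3-carboxylic acid | OC(=O)c1c(-c2ccc(OC)c3CCC(C)(C)Oc23)oc2cc(O)ccc12 | intermediate
14 | 6-acetoxy-2-(5-methoxy-2,2-dimethyl-3,4-dihydro-2H-chromen-8-yl)-1-benzofuran-3-carboxylic acid | CC(=O)Oc1ccc2c(C(=O)O)c(-c3ccc(OC)c4CCC(C)(C)Oc34)oc2c1 | intermediate
15 | 9-acetoxy-3-methoxycoumestan with a 2,2-dimethyl-3,4-dihydro-2H-pyran ring fused at C1 (O) and C2 (CH2) | COc1cc2oc(=O)c3c4ccc(OC(C)=O)cc4oc3c2c2c1CCC(C)(C)O2 | intermediate
16 | 9-hydroxy-3-methoxycoumestan with a 2,2-dimethyl-3,4-dihydro-2H-pyran ring fused at C1 (O) and C2 (CH2), CNP0304440.0 | COc1cc2oc(=O)c3c4ccc(O)cc4oc3c2c2c1CCC(C)(C)O2 | target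

## Step count and risk

Total step count: 10. Longest linear sequence: 8 steps (steps 3 to 10, from 4); steps 1 and 2 make the second fragment.

**Step 9 (key step).**
- **What may go wrong:** Ring A may be oxidized outside the palladium cycle. The trivalent iodine reagent may induce ipso attack of the carboxylate at C11b, which is activated by the para-methoxy and ortho-alkoxy groups, with dearomatization, or acetoxylation at the nucleophilic C4 position. Cyclopalladation of the twisted, ortho-alkoxy-substituted biaryl may also be slow, leaving time for protodecarboxylation of the heteroaryl acid.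
- **Fallback:** The C–H oxygenation is abandoned and the C4a oxygen is carried from the start. Setting out from 5, 9 and 3, bought 2',6'-dihydroxy-4'-methoxyacetophenone F1 is mono-O-alkylated with 5 (DBU, CuCl2·2H2O cat., MeCN) to 1-{2-hydroxy-4-methoxy-6-[(2-methylbut-3-yn-2-yl)oxy]phenyl}ethan-1-one F2. Heating rearranges this, as in step 4, to 1-(7-hydroxy-5-methoxy-2,2-dimethyl-2H-chromen-8-yl)ethan-1-one F3. Benzylation (BnBr, K2CO3, DMF) gives 1-[7-(benzyloxy)-5-methoxy-2,2-dimethyl-2H-chromen-8-yl]ethan-1-one F4. Claisen condensation with 9 (NaH, THF) gives benzyl 3-[7-(benzyloxy)-5-methoxy-2,2-dimethyl-2H-chromen-8-yl]-3-oxopropanoate F5. The CuI and K2CO3 annulation with 3 gives benzyl 6-(benzyloxy)-2-[7-(benzyloxy)-5-methoxy-2,2-dimethyl-2H-chromen-8-yl]-1-benzofuran-3-carboxylate F6. Hydrogenation (H2, Pd/C) should give 6-hydroxy-2-(7-hydroxy-5-methoxy-2,2-dimethyl-3,4-dihydro-2H-chromen-8-yl)-1-benzofuran-3-carboxylic acid F7. F7 lactonizes between the carboxyl group and the ring A hydroxyl (TsOH cat., toluene, reflux) and so comes back to the route at 16.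

**Step 6.**
- **What may go wrong:** Retro-Claisen loss of the aroyl group from 11 under carbonate at 100 °C, or stalling of the enol O-arylation because the ketone carries a hindered ortho-alkoxyaryl group.
- **Fallback:** The furan is built from an alkyne with carbon monoxide as the source of C6. Setting out from 8, one-pot enol phosphate formation and elimination (LDA, ClP(O)(OEt)2, then LDA, THF) gives 8-ethynyl-5-methoxy-2,2-dimethyl-2H-chromene F8. Sonogashira coupling (PdCl2(PPh3)2, CuI, Et3N, rt) with 5-(benzyloxy)-2-iodophenol F9, made from 3-(benzyloxy)phenol and N-iodosuccinimide, gives 5-(benzyloxy)-2-[(5-methoxy-2,2-dimethyl-2H-chromen-8-yl)ethynyl]phenol F10. Alkoxycarbonylative annulation (PdI2, thiourea, CBr4, Cs2CO3, CO 1 atm, benzyl alcohol, 45 °C) closes the furan by oxypalladation and adds the ester by CO insertion, coming back to the route at 12.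

**Step 3.**
- **What may go wrong:** Slow O-alkylation of the chelated, hindered phenoxide by the tertiary propargylic chloride, with elimination of 5 to an enyne taking over.
- **Fallback:** Setting out from 4, the chromene is made directly and comes back to the route at 8, bypassing 6 and step 4. 4 is heated with 3-methylbut-2-enal, PhB(OH)2 and a catalytic carboxylic acid in toluene with removal of water. Boron-templated ortho-hydroxyalkylation at the carbon between hydroxyl and methoxy, loss of water to an ortho-quinone methide and oxa-6π electrocyclization should follow. No new isolated compound is involved.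

**Step 5.**
- **What may go wrong:** Benzyl transfer from 9 to the enolate in place of acyl transfer, or incomplete acylation of the hindered ketone enolate.
- **Fallback:** The methyl ester series is used, at the cost of one more step. Setting out from 8, NaH and dimethyl carbonate give methyl 3-(5-methoxy-2,2-dimethyl-2H-chromen-8-yl)-3-oxopropanoate F11. The CuI and K2CO3 annulation with 3 gives methyl 6-(benzyloxy)-2-(5-methoxy-2,2-dimethyl-2H-chromen-8-yl)-1-benzofuran-3-carboxylate F12. Saponification (NaOH, MeOH/H2O, reflux) gives 6-(benzyloxy)-2-(5-methoxy-2,2-dimethyl-2H-chromen-8-yl)-1-benzofuran-3-carboxylic acid F13. Hydrogenation (H2, Pd/C) comes back to the route at 13.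

## Further compounds

F1 | step 9 | 2',6'-dihydroxy-4'-methoxyacetophenone (bought) | CC(=O)c1c(O)cc(OC)cc1O
F2 | step 9 | 1-{2-hydroxy-4-methoxy-6-[(2-methylbut-3-yn-2-yl)oxy]phenyl}ethan-1-one | CC(=O)c1c(O)cc(OC)cc1OC(C)(C)C#C
F3 | step 9 | 1-(7-hydroxy-5-methoxy-2,2-dimethyl-2H-chromen-8-yl)ethan-1-one | CC(=O)c1c(O)cc(OC)c2C=CC(C)(C)Oc12
F4 | step 9 | 1-[7-(benzyloxy)-5-methoxy-2,2-dimethyl-2H-chromen-8-yl]ethan-1-one | CC(=O)c1c(OCc2ccccc2)cc(OC)c2C=CC(C)(C)Oc12
F5 | step 9 | benzyl 3-[7-(benzyloxy)-5-methoxy-2,2-dimethyl-2H-chromen-8-yl]-3-oxopropanoate | O=C(CC(=O)OCc1ccccc1)c1c(OCc2ccccc2)cc(OC)c2C=CC(C)(C)Oc12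
F6 | step 9 | benzyl 6-(benzyloxy)-2-[7-(benzyloxy)-5-methoxy-2,2-dimethyl-2H-chromen-8-yl]-1-benzofuran-3-carboxylate | O=C(OCc1ccccc1)c1c(-c2c(OCc3ccccc3)cc(OC)c3C=CC(C)(C)Oc23)oc2cc(OCc3ccccc3)ccc12
F7 | step 9 | 6-hydroxy-2-(7-hydroxy-5-methoxy-2,2-dimethyl-3,4-dihydro-2H-chromen-8-yl)-1-benzofuran-3-carboxylic acid | OC(=O)c1c(-c2c(O)cc(OC)c3CCC(C)(C)Oc23)oc2cc(O)ccc12
F8 | step 6 | 8-ethynyl-5-methoxy-2,2-dimethyl-2H-chromene | C#Cc1ccc(OC)c2C=CC(C)(C)Oc12
F9 | step 6 | 5-(benzyloxy)-2-iodophenol | Oc1cc(OCc2ccccc2)ccc1I
F10 | step 6 | 5-(benzyloxy)-2-[(5-methoxy-2,2-dimethyl-2H-chromen-8-yl)ethynyl]phenol | Oc1cc(OCc2ccccc2)ccc1C#Cc1ccc(OC)c2C=CC(C)(C)Oc12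
F0 | step 3 | none | none
F11 | step 5 | methyl 3-(5-methoxy-2,2-dimethyl-2H-chromen-8-yl)-3-oxopropanoate | COC(=O)CC(=O)c1ccc(OC)c2C=CC(C)(C)Oc12
F12 | step 5 | methyl 6-(benzyloxy)-2-(5-methoxy-2,2-dimethyl-2H-chromen-8-yl)-1-benzofuran-3-carboxylate | COC(=O)c1c(-c2ccc(OC)c3C=CC(C)(C)Oc23)oc2cc(OCc3ccccc3)ccc12
F13 | step 5 | 6-(benzyloxy)-2-(5-methoxy-2,2-dimethyl-2H-chromen-8-yl)-1-benzofuran-3-carboxylic acid | OC(=O)c1c(-c2ccc(OC)c3C=CC(C)(C)Oc23)oc2cc(OCc3ccccc3)ccc12
A1 | alternative 1 | 2H-chromene carrying ring A with its methoxy group and the fused 2,2-dimethyldihydropyran ring | COc1cc2OCC=Cc2c2OC(C)(C)CCc12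
A2 | alternative 1 | 5-(benzyloxy)-2-iodophenol | Oc1cc(OCc2ccccc2)ccc1I
A3 | alternative 1 | cis-fused 9-benzyloxy pterocarpan with ring A methoxy and dimethylpyran (racemic, one enantiomer drawn) | COc1cc2OC[C@H]3c4ccc(OCc5ccccc5)cc4O[C@H]3c2c2OC(C)(C)CCc12
A4 | alternative 2 | 6-(benzyloxy)-2-bromo-1-benzofuran-3-carboxylic acid | OC(=O)c1c(Br)oc2cc(OCc3ccccc3)ccc12
A5 | alternative 2 | phloroglucinol | Oc1cc(O)cc(O)c1
A6 | alternative 2 | 9-(benzyloxy)-1,3-dihydroxy-6H-benzofuro[3,2-c]chromen-6-one | Oc1cc(O)c2c(c1)oc(=O)c1c3ccc(OCc4ccccc4)cc3oc12
A7 | alternative 3 | methyl 2-[4-(benzyloxy)-2-oxocyclohex-3-en-1-yl]-3-[7-(benzyloxy)-5-methoxy-2,2-dimethyl-3,4-dihydro-2H-chromen-8-yl]-3-oxopropanoate (mixture of stereoisomers) | COC(=O)C(C1CCC(OCc2ccccc2)=CC1=O)C(=O)c1c(OCc2ccccc2)cc(OC)c2CCC(C)(C)Oc12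
A8 | alternative 3 | methyl 6-(benzyloxy)-2-[7-(benzyloxy)-5-methoxy-2,2-dimethyl-3,4-dihydro-2H-chromen-8-yl]-4,5-dihydro-1-benzofuran-3-carboxylate | COC(=O)c1c(-c2c(OCc3ccccc3)cc(OC)c3CCC(C)(C)Oc23)oc2C=C(OCc3ccccc3)CCc12
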